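**Assumption:** the target is the (2S)-flavan as drawn, and (S)-2-chloro-1-(2,4-dichlorophenyl)ethanol (the bulk luliconazole intermediate, ≥99% ee) is taken as an inexpensive commercial enantiopure starting material. The route has not been run; conditions are standard for each reaction type.

## Retrosynthetic overview

1. Target 14 ⇐ enal 13 (1,2-reduction) ⇐ 8-allylflavan 12 by cross-metathesis with methacrolein, which sets the (E)-olefin.
2. The two B-ring OH groups ⇐ the two aryl C–Cl bonds of 10 (borylation/oxidation); the chlorides keep the benzylic carbon electron-poor until the ring is closed.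
3. The pyran ring is the only ring formed (both arenes are bought): Mitsunobu SN2 closure of diol 9 with inversion, the stereocentre coming from chlorohydrin 5.
4. C4–C4a bond ⇐ B-alkyl Suzuki coupling of allylic alcohol 7 (from 5 by one-carbon homologation) with bromophenol 4.
5. Key step: the C8–C1'' bond ⇐ aromatic Claisen [3,3] rearrangement of allyl ether 2, directed between the two oxygens by the ortho-bromine.

## Route

**Step 1**
Reactants: 1 2-bromo-5-methoxyphenol
Product: 2 2-(allyloxy)-1-bromo-4-methoxybenzene
Conditions: allyl bromide, K2CO3, acetone, reflux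
Reagents that add atoms: allyl bromide, C=CCBr
Why: Williamson O-allylation of the phenoxide is clean because the phenol is the only acidic or nucleophilic site.

**Step 2**
Reactants: 2 2-(allyloxy)-1-bromo-4-methoxybenzene
Product: 4 2-allyl-6-bromo-3-methoxyphenol, via ortho-dienone 3 (not isolated)
Conditions: N,N-diethylaniline, 190 °C, sealed tube
Reagents that add atoms: none
Why: Aromatic Claisen [3,3]-sigmatropic rearrangement in which the bromine blocks one ortho carbon, so the allyl terminus bonds only to the carbon between the two oxygens (future C8) and dienone 3 tautomerises to the phenol.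

**Step 3**
Reactants: 5 (S)-2-chloro-1-(2,4-dichlorophenyl)ethan-1-ol
Product: 7 (R)-1-(2,4-dichlorophenyl)prop-2-en-1-ol, via (S)-2-(2,4-dichlorophenyl)oxirane 6 (not isolated)
Conditions: NaH, THF, 0 °C to rt; then added to Me3S+ I−/n-BuLi (3 equiv), THF, −10 °C to rt
Reagents that add atoms: trimethylsulfonium iodide, C[S+](C)C.[I-]
Why: Williamson closure to the epoxide followed by sulfonium-ylide one-carbon homologation (ylide opens the terminal CH2, a second ylide triggers loss of Me2S) never breaks the carbinol C–O bond, so the bought stereocentre is retained (S becomes R only through the CIP priority change from CH2Cl to vinyl).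

**Step 4**
Reactants: 7 (R)-1-(2,4-dichlorophenyl)prop-2-en-1-ol; 4 2-allyl-6-bromo-3-methoxyphenol
Product: 9 2-allyl-6-[(3R)-3-(2,4-dichlorophenyl)-3-hydroxypropyl]-3-methoxyphenol, via bis(9-BBN) adduct 8 (not isolated)
Conditions: 9-BBN (2.2 equiv), THF, 0 °C to rt; then 4, PdCl2(dppf) (5 mol%), 3 M aq NaOH, THF, 65 °C
Reagents that add atoms: none
Why: Anti-Markovnikov hydroboration then B-alkyl Suzuki–Miyaura coupling, in which Pd(dppf) inserts into the C–Br bond but not the aryl C–Cl bonds, the borane is consumed before the allyl-bearing partner is added, and the stereocentre is not involved.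

**Step 5**
Reactants: 9 2-allyl-6-[(3R)-3-(2,4-dichlorophenyl)-3-hydroxypropyl]-3-methoxyphenol
Product: 10 (2S)-8-allyl-2-(2,4-dichlorophenyl)-7-methoxychromane
Conditions: PPh3, DIAD, THF (0.02 M), 0 °C to rt
Reagents that add atoms: none
Why: Intramolecular Mitsunobu etherification closes the pyran ring by SN2 with clean inversion (R to S), because the electron-poor dichloroaryl group disfavours benzylic ionisation.

**Step 6**
Reactants: 10 (2S)-8-allyl-2-(2,4-dichlorophenyl)-7-methoxychromane
Product: 12 4-[(2S)-8-allyl-7-methoxychroman-2-yl]benzene-1,3-diol, via bis(pinacolboronate) 11 (not isolated)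
Conditions: B2pin2 (3 equiv), Pd2(dba)3 (2 mol%), XPhos (8 mol%), KOAc, dioxane, 100 °C; then 30% aq H2O2, aq NaHCO3, THF, 0 °C to rt
Reagents that add atoms: hydrogen peroxide, OO; bis(pinacolato)diboron, CC1(C)OB(OC1(C)C)B1OC(C)(C)C(C)(C)O1 (its boron stays only in 11)
Why: Miyaura borylation of both aryl chlorides followed by ipso-oxidation (B-to-O 1,2-aryl shift) gives the resorcinol under cold, near-neutral conditions that avoid quinone-methide opening of the now electron-rich benzylic ether, so C2 is not scrambled.

**Step 7**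
Reactants: 12 4-[(2S)-8-allyl-7-methoxychroman-2-yl]benzene-1,3-diol
Product: 13 (2E)-4-[(2S)-2-(2,4-dihydroxyphenyl)-7-methoxychroman-8-yl]-2-methylbut-2-enal
Conditions: methacrolein (10 equiv), Hoveyda–Grubbs II (5 mol%), CH2Cl2, 40 °C
Reagents that add atoms: methacrolein, CC(=C)C=O
Why: Olefin cross-metathesis of the terminal allyl group with an electron-poor 1,1-disubstituted partner gives the (E)-2-methyl enal under thermodynamic control and tolerates free phenols.

**Step 8**
Reactants: 13 (2E)-4-[(2S)-2-(2,4-dihydroxyphenyl)-7-methoxychroman-8-yl]-2-methylbut-2-enal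
Product: 14 morusyunnansin E
Conditions: NaBH4, CeCl3·7H2O, MeOH, −20 °C
Reagents that add atoms: none
Why: Luche 1,2-reduction converts the enal into the allylic alcohol without touching the olefin geometry or the C2 stereocentre.

## Compound list

1 | 2-bromo-5-methoxyphenol | COc1ccc(Br)c(O)c1 | starting material
2 | 2-(allyloxy)-1-bromo-4-methoxybenzene | COc1ccc(Br)c(OCC=C)c1 | intermediate
3 | 6-allyl-2-bromo-5-methoxycyclohexa-2,4-dien-1-one (ortho-dienone) | COC1=CC=C(Br)C(=O)C1CC=C | intermediate (not isolated)
4 | 2-allyl-6-bromo-3-methoxyphenol | COc1ccc(Br)c(O)c1CC=C | intermediate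
5 | (S)-2-chloro-1-(2,4-dichlorophenyl)ethan-1-ol | O[C@H](CCl)c1ccc(Cl)cc1Cl | starting material
6 | (S)-2-(2,4-dichlorophenyl)oxirane | O1C[C@@H]1c1ccc(Cl)cc1Cl | intermediate (not isolated)
7 | (R)-1-(2,4-dichlorophenyl)prop-2-en-1-ol | O[C@H](C=C)c1ccc(Cl)cc1Cl | intermediate
8 | 9-[(1R)-3-(9-borabicyclo[3.3.1]nonan-9-yl)-1-(2,4-dichlorophenyl)propoxy]-9-borabicyclo[3.3.1]nonane (bis(9-BBN) adduct) | C1CCC2CCCC1B2O[C@H](CCB1C2CCCC1CCC2)c1ccc(Cl)cc1Cl | intermediate (not isolated)
9 | 2-allyl-6-[(3R)-3-(2,4-dichlorophenyl)-3-hydroxypropyl]-3-methoxyphenol | O[C@H](CCc1ccc(OC)c(CC=C)c1O)c1ccc(Cl)cc1Cl | intermediate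
10 | (2S)-8-allyl-2-(2,4-dichlorophenyl)-7-methoxychromane | COc1ccc2c(c1CC=C)O[C@H](c1ccc(Cl)cc1Cl)CC2 | intermediate
11 | (2S)-8-allyl-2-[2,4-bis(4,4,5,5-tetramethyl-1,3,2-dioxaborolan-2-yl)phenyl]-7-methoxychromane | COc1ccc2c(c1CC=C)O[C@H](c1ccc(B3OC(C)(C)C(C)(C)O3)cc1B1OC(C)(C)C(C)(C)O1)CC2 | intermediate (not isolated)
12 | 4-[(2S)-8-allyl-7-methoxychroman-2-yl]benzene-1,3-diol | COc1ccc2c(c1CC=C)O[C@H](c1ccc(O)cc1O)CC2 | intermediate
13 | (2E)-4-[(2S)-2-(2,4-dihydroxyphenyl)-7-methoxychroman-8-yl]-2-methylbut-2-enal | COc1ccc2c(c1C/C=C(\C)C=O)O[C@H](c1ccc(O)cc1O)CC2 | intermediate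
14 | morusyunnansin E | COc1ccc2c(c1C/C=C(\C)CO)O[C@H](c1ccc(O)cc1O)CC2 | target

## Step count and risks

Total: 8 steps. Longest linear sequence: 7 steps (steps 1, 2, 4, 5, 6, 7, 8 from 1; the branch from 5 is 6 steps).

**Step 6 (double borylation/oxidation).** The hindered ortho-chloride may borylate slowly or protodeboronate, and the allyl group may isomerise under Pd. The fallback sets out from 10 and replaces C–B chemistry by direct C–O coupling: Pd-catalysed etherification of both C–Cl bonds with 2-(trimethylsilyl)ethanol (RockPhos Pd G3, Cs2CO3, toluene, 90 °C) gives (2S)-8-allyl-2-{2,4-bis[2-(trimethylsilyl)ethoxy]phenyl}-7-methoxychromane F3. Fluoride-induced β-elimination (CsF, DMF, 60 °C, short reaction time) then frees both phenols, and the route is rejoined at 12.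

**Step 4 (B-alkyl Suzuki on a free ortho-bromophenol).** The electron-rich phenoxide may undergo oxidative addition sluggishly. The fallback sets out from 2 (with 7) and swaps the order of coupling and rearrangement: 7 is hydroborated to 8 as before and coupled with allyl ether 2 under the same Pd conditions to give (1R)-3-[2-(allyloxy)-4-methoxyphenyl]-1-(2,4-dichlorophenyl)propan-1-ol F2. Its aromatic Claisen rearrangement (N,N-diethylaniline, 190 °C; only one ortho carbon is free) then gives the phenol, rejoining the route at 9.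

**Step 3 (ylide homologation).** Oxetane formation or attack at the benzylic epoxide carbon could compete. The fallback sets out from 5: the epoxide 6 is formed as before and opened at its terminal carbon with phenylselenomethyllithium (from bis(phenylseleno)methane and n-BuLi, THF, −78 °C) to give (1R)-1-(2,4-dichlorophenyl)-3-(phenylselanyl)propan-1-ol F1. Oxidation (H2O2, pyridine, CH2Cl2, 0 °C to rt) and selenoxide syn-elimination installs the terminal alkene, rejoining the route at 7.

## Further compounds

F1 | step 3 | (1R)-1-(2,4-dichlorophenyl)-3-(phenylselanyl)propan-1-ol | O[C@H](CC[Se]c1ccccc1)c1ccc(Cl)cc1Cl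
F2 | step 4 | (1R)-3-[2-(allyloxy)-4-methoxyphenyl]-1-(2,4-dichlorophenyl)propan-1-ol | O[C@H](CCc1ccc(OC)cc1OCC=C)c1ccc(Cl)cc1Cl
F3 | step 6 | (2S)-8-allyl-2-{2,4-bis[2-(trimethylsilyl)ethoxy]phenyl}-7-methoxychromane | COc1ccc2c(c1CC=C)O[C@H](c1ccc(OCC[Si](C)(C)C)cc1OCC[Si](C)(C)C)CC2
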